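**Retrosynthetic overview** (gibberellane numbering in the text)

1. C-7 acid from its methyl ester; 16-methylene from a 16-ketone; cis-2,3-diol from a 2,3-alkene; ring A by ring-closing metathesis of a C-4 vinyl and a C-10 allyl group.
2. The 19,20-lactone by reduction/re-oxidation of a transposed 20,19-lactone; the C-4 quaternary centre by convex-face vinylation of the lactone enolate.
3. Ring B by an intramolecular [3+2] cycloaddition: a spiro cyclopropylidene silyl ketene acetal opens with strain release to a dipolar trimethylenemethane (C-5/C-6/C-8, C-7 as acetal carbon), which adds to a tethered (Z)-enoate (C-9=C-10, C-20 ester). This forms C-8–C-9 and C-5–C-10 and closes rings B and C onto ring D.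
4. Enabling feature: in ring B, C-6 (the middle atom of the C-5–C-6–C-8 arc opposite the C-9–C-10 bond) carries the carboxyl carbon C-7, and C-10 carries the oxidised carbon C-20. Ring B is therefore a 2-carboxy-trimethylenemethane plus an acrylate, and C-8 is a ring-D carbon 1,3 to C-13, so a two-carbon tether from C-13 closes ring C in the same event.
5. Ring order: D (bought as a cyclopentenone) → spiro cyclopropane → B and C together → lactone → A.

Key step: step 10

Assumption: alcohol 6 is used as the racemate and the isomer mixtures at C-4, C-5, C-6 and C-8 before step 10 are carried on purpose, because step 10 planarises C-5, C-6 and C-8 and the enolate of step 14 erases C-4.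

**Route**

Step 1
Reactants: 1 (R)-4-[(tert-butyldimethylsilyl)oxy]cyclopent-2-en-1-one
Product: 2 (3S,4R)-4-[(tert-butyldimethylsilyl)oxy]-3-ethenylcyclopentan-1-one
Conditions: CH2=CHMgBr, CuI (10 mol%), THF, −78 °C; aq. NH4Cl
Reagents that add atoms: vinylmagnesium bromide, C=C[Mg]Br
Why: Copper-catalysed conjugate addition should occur anti to the silyloxy group, setting the future C-13 centre trans to oxygen, and the regiospecific enolate cannot eliminate the silyloxy group.

Step 2
Reactants: 2 (3S,4R)-4-[(tert-butyldimethylsilyl)oxy]-3-ethenylcyclopentan-1-one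
Product: 3 tert-butyl{[(1R,2S)-2-ethenyl-4-methylidenecyclopentyl]oxy}dimethylsilane
Conditions: Zn, CH2Br2, TiCl4, THF; then 2, CH2Cl2, 0–25 °C
Reagents that add atoms: dibromomethane, BrCBr
Why: Lombardo methylenation is non-basic, so the beta-silyloxy ketone should be methylenated without the elimination a Wittig ylide could cause, and no stereocentre is touched.

Step 3
Reactants: 3 tert-butyl{[(1R,2S)-2-ethenyl-4-methylidenecyclopentyl]oxy}dimethylsilane
Product: 5 tert-butyl{[(1R,2S)-2-(2-iodoethyl)-4-methylidenecyclopentyl]oxy}dimethylsilane, via alkylzirconocene chloride 4 (not isolated)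
Conditions: Cp2Zr(H)Cl, THF, 25 °C; then I2, 0 °C
Reagents that add atoms: iodine, II
Why: Hydrozirconation is selective for the monosubstituted vinyl group over the 1,1-disubstituted alkene and places zirconium at the terminal carbon, and iodinolysis then gives the primary iodide.

Step 4
Reactants: 6 (±)-2-methylbut-3-en-1-ol
Product: 7 (±)-triethyl[(2-methylbut-3-en-1-yl)oxy]silane
Conditions: Et3SiCl, imidazole, CH2Cl2, 0 °C
Reagents that add atoms: chlorotriethylsilane, CC[Si](Cl)(CC)CC
Why: Standard silylation of a primary alcohol gives the metathesis partner that carries C-4, C-18 and C-19.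

Step 5
Reactants: 5 tert-butyl{[(1R,2S)-2-(2-iodoethyl)-4-methylidenecyclopentyl]oxy}dimethylsilane; 7 (±)-triethyl[(2-methylbut-3-en-1-yl)oxy]silane
Product: 8 trisubstituted alkene (C-8=C-5) carrying the C-4 side chain
Conditions: RuCl2(=CHPh)(PCy3)(H2IMes) (second-generation Grubbs catalyst, 5 mol%), 7 (3 equiv), CH2Cl2, 40 °C
Reagents that add atoms: none
Why: Olefin cross-metathesis of the unhindered 1,1-disubstituted alkene with an excess of the monosubstituted partner should give the trisubstituted alkene with loss of ethylene, and its E/Z ratio is irrelevant.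

Step 6
Reactants: 8 trisubstituted alkene (C-8=C-5) carrying the C-4 side chain
Product: 9 spiro cyclopropane methyl ester
Conditions: Rh2(OAc)4 (1 mol%), N2CHCO2Me (slow addition), CH2Cl2, 25 °C
Reagents that add atoms: methyl diazoacetate, COC(=O)C=[N+]=[N-]
Why: Rhodium-carbenoid cyclopropanation of the only alkene present installs C-6 and C-7, and every diastereomer at the three cyclopropane carbons is acceptable.

Step 7
Reactants: 9 spiro cyclopropane methyl ester
Product: 10 cyclopropylidene silyl ketene acetal
Conditions: LiN(i-Pr)2, t-BuMe2SiCl (in situ), THF/DMPU, −78 to −40 °C; pentane, filtration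
Reagents that add atoms: tert-butyldimethylsilyl chloride, CC(C)(C)[Si](C)(C)Cl
Why: The cyclopropane alpha-hydrogen at C-6 is the only acidic C–H, and in situ O-silylation of the ester enolate should outrun its alkylation by the primary iodide.

Step 8
Reactants: 11 methyl pent-4-enoate
Product: 13 methyl (2Z)-2-({[(trifluoromethyl)sulfonyl]oxy}methylidene)pent-4-enoate, via sodium enolate 12 (not isolated)
Conditions: NaH, HCO2Et, THF, 0–25 °C; then Tf2O, −78 °C
Reagents that add atoms: ethyl formate, CCOC=O; trifluoromethanesulfonic anhydride, O=S(=O)(OS(=O)(=O)C(F)(F)F)C(F)(F)F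
Why: Claisen formylation gives the chelated sodium (Z)-enolate, and O-triflation keeps the oxygen cis to the ester, which fixes the alkene geometry needed in step 10.

Step 9
Reactants: 10 cyclopropylidene silyl ketene acetal; 13 methyl (2Z)-2-({[(trifluoromethyl)sulfonyl]oxy}methylidene)pent-4-enoate
Product: 15 cyclopropylidene silyl ketene acetal with tethered (Z)-enoate, via alkylzinc iodide 14 (not isolated)
Conditions: Zn dust, LiCl, THF, 25 °C; then 13, Pd(PPh3)4 (5 mol%), THF, 25 °C
Reagents that add atoms: none
Why: Zinc insertion into the primary C–I bond and Negishi coupling with the enol triflate are neutral and anhydrous, spare the ketene acetal and retain the (Z) geometry.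

Step 10
Reactants: 15 cyclopropylidene silyl ketene acetal with tethered (Z)-enoate
Product: 18 B/C/D tricyclic hydroxy diester, via dipolar trimethylenemethane 16 (not isolated), via cycloadduct silyl ketene acetal 17 (not isolated)
Conditions: PhMe, 110 °C; then pyridinium p-toluenesulfonate, MeOH, 25 °C
Reagents that add atoms: none
Why: Proposed new method: on heating, the donor-substituted alkylidenecyclopropane should ionise its distal, fully substituted C-5–C-8 bond (release of alkylidenecyclopropane strain, push from the two ketene-acetal oxygens) to the dipolar trimethylenemethane 16, an allyl anion over C-5/C-6/C-8 beside a dioxycarbenium ion at C-7, which adds to the tethered (Z)-enoate in a concerted suprafacial six-electron [3+2] step that ends with C-6 collapsing onto C-7 to give ketene acetal 17; the closest known reaction is the thermal dipolar-trimethylenemethane [3+2] cycloaddition of 2-alkylidenecyclopropanone acetals with electron-poor alkenes, which differs only in which ring bond is ionised. Ring B closes as the five-membered cycloadduct ring (C-8–C-9 and C-5–C-10), and ring C closes at the same time in a 6-exo sense through the tether C-14–C-13–C-12–C-11, which creates the bicyclo[3.2.1]octane with ring D. C-8 is set by the tether, because the enoate can only reach the face of ring D that carries the C-13 chain; C-9 and C-10 are set by the (Z) geometry of the enoate (C-11 and C-20 end up cis); C-5 is set by the side chain taking the outside position of the allyl anion and the ester sitting endo over the cationic C-7, which places the C-4 chain cis to C-20. The selectivities needed are regiochemistry (C-8, not C-5, to the beta-carbon C-9), which the tether enforces because the alternative closes an eight-membered ring, and bonding through the two carbon termini and not through C-7, which a non-polar solvent and an acrylate-type acceptor favour. Because ring opening is reversible and planarises C-5, C-6 and C-8, every cyclopropane diastereomer of 15 should funnel into the same intermediate, and methanolysis then gives the C-7 methyl ester and frees the C-19 alcohol.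

Step 11
Reactants: 18 B/C/D tricyclic hydroxy diester
Product: 20 transposed 20,19-lactone, via C-6-epimerised hydroxy diester 19 (not isolated)
Conditions: NaOMe (0.3 equiv), MeOH, 50 °C; AcOH; then pyridinium p-toluenesulfonate, PhMe, 80 °C
Reagents that add atoms: none
Why: Methoxide should equilibrate the C-6 ester through its enolate to the more stable epimer trans to the C-5 side chain, and lactonisation of the C-19 alcohol onto the cis C-20 ester then marks C-20 as the only lactone carbonyl.

Step 12
Reactants: 20 transposed 20,19-lactone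
Product: 21 19,20-diol
Conditions: LiBH4, THF, 0 °C
Reagents that add atoms: none
Why: A delta-lactone is reduced by LiBH4 much faster than the hindered C-7 methyl ester, so the diol should form chemoselectively.

Step 13
Reactants: 21 19,20-diol
Product: 22 19,20-lactone
Conditions: TEMPO (10 mol%), PhI(OAc)2, CH2Cl2, 25 °C
Reagents that add atoms: none
Why: Oxoammonium oxidation should prefer the less hindered C-19 alcohol over the neopentyl C-20 alcohol, and the aldehyde is trapped as the lactol and oxidised on to the lactone.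

Step 14
Reactants: 22 19,20-lactone
Product: 24 C-4 [2-(phenylsulfinyl)ethyl] lactone, via lithium lactone enolate 23 (not isolated)
Conditions: LiN(i-Pr)2, THF, −78 °C; then CH2=CHS(O)Ph, −78 to −20 °C; AcOH
Reagents that add atoms: phenyl vinyl sulfoxide, C=CS(=O)c1ccccc1
Why: The lactone alpha-hydrogen at C-4 is more acidic than the ester alpha-hydrogen at C-6, and Michael addition to the vinyl sulfoxide should occur on the convex face of the cis-fused lactone/ring-B bicycle, which sets the C-4 quaternary centre with the new chain cis to the C-10 allyl group.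

Step 15
Reactants: 24 C-4 [2-(phenylsulfinyl)ethyl] lactone
Product: 25 C-4 vinyl lactone
Conditions: PhMe, CaCO3, 110 °C
Reagents that add atoms: none
Why: Sulfoxide pyrolysis (thermal syn-elimination) can only proceed towards the one beta-carbon that bears hydrogen and unveils the vinyl group.

Step 16
Reactants: 25 C-4 vinyl lactone
Product: 26 tetracyclic 2,3-alkene
Conditions: RuCl2(=CHPh)(PCy3)(H2IMes) (second-generation Grubbs catalyst, 5 mol%), CH2Cl2, 40 °C
Reagents that add atoms: none
Why: Ring-closing metathesis of the vinyl and allyl groups, held cis on the lactone ring, should close ring A as a bicyclo[3.3.1]nonene with loss of ethylene.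

Step 17
Reactants: 26 tetracyclic 2,3-alkene
Product: 27 C-16 alcohol
Conditions: Bu4NF, THF, 25 °C
Reagents that add atoms: none
Why: Fluoride cleaves the secondary silyl ether and leaves the ester and lactone untouched.

Step 18
Reactants: 27 C-16 alcohol
Product: 28 C-16 ketone
Conditions: Dess–Martin periodinane, CH2Cl2, 25 °C
Reagents that add atoms: none
Why: Dess–Martin oxidation of the only alcohol gives the ketone, and the adjacent C-13 is now a bridgehead and cannot epimerise.

Step 19
Reactants: 28 C-16 ketone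
Product: 29 cis-2,3-diol
Conditions: OsO4 (5 mol%), N-methylmorpholine N-oxide, acetone/H2O, 25 °C
Reagents that add atoms: N-methylmorpholine N-oxide, C[N+]1([O-])CCOCC1; water, O
Why: Upjohn dihydroxylation is syn and should occur on the exo face of the bicyclo[3.3.1]nonene, away from the lactone bridge, giving both hydroxyls on the face of the C-4 methyl group.

Step 20
Reactants: 29 cis-2,3-diol
Product: 30 methyl ester of the target
Conditions: Zn, CH2Br2, TiCl4, THF; then 29, CH2Cl2, 0–25 °C
Reagents that add atoms: dibromomethane, BrCBr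
Why: Lombardo methylenation is selective for ketones over esters and lactones and is non-basic, so the beta-hydroxy lactone should escape retro-aldol epimerisation at C-3.

Step 21
Reactants: 30 methyl ester of the target
Product: 31 CNP0332607.1
Conditions: n-PrSLi, HMPA, 25 °C; then aq. HCl
Reagents that add atoms: none
Why: Thiolate SN2 dealkylation at the ester methyl group cleaves the hindered C-7 ester without hydroxide, which would open the lactone or trigger retro-aldol epimerisation.

**Compound list**

1 | (R)-4-[(tert-butyldimethylsilyl)oxy]cyclopent-2-en-1-one | O=C1C=C[C@H](O[Si](C)(C)C(C)(C)C)C1 | starting material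
2 | (3S,4R)-4-[(tert-butyldimethylsilyl)oxy]-3-ethenylcyclopentan-1-one | O=C1C[C@@H](C=C)[C@H](O[Si](C)(C)C(C)(C)C)C1 | intermediate
3 | tert-butyl{[(1R,2S)-2-ethenyl-4-methylidenecyclopentyl]oxy}dimethylsilane | C=C1C[C@@H](C=C)[C@H](O[Si](C)(C)C(C)(C)C)C1 | intermediate
4 | alkylzirconocene chloride from terminal hydrozirconation of the vinyl group of 3 | C=C1C[C@@H](CC[Zr](Cl)(C2C=CC=C2)C2C=CC=C2)[C@H](O[Si](C)(C)C(C)(C)C)C1 | intermediate
5 | tert-butyl{[(1R,2S)-2-(2-iodoethyl)-4-methylidenecyclopentyl]oxy}dimethylsilane | C=C1C[C@@H](CCI)[C@H](O[Si](C)(C)C(C)(C)C)C1 | intermediate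
6 | (±)-2-methylbut-3-en-1-ol | C=CC(C)CO | starting material
7 | (±)-triethyl[(2-methylbut-3-en-1-yl)oxy]silane | C=CC(C)CO[Si](CC)(CC)CC | intermediate
8 | tert-butyl{[(1R,2S)-2-(2-iodoethyl)-4-{2-methyl-3-[(triethylsilyl)oxy]propylidene}cyclopentyl]oxy}dimethylsilane (E/Z and side-chain epimer mixture) | CC(CO[Si](CC)(CC)CC)C=C1C[C@@H](CCI)[C@H](O[Si](C)(C)C(C)(C)C)C1 | intermediate
9 | methyl (5S,6R)-6-[(tert-butyldimethylsilyl)oxy]-5-(2-iodoethyl)-2-{1-[(triethylsilyl)oxy]propan-2-yl}spiro[2.4]heptane-1-carboxylate (mixture at the cyclopropane carbons and the side chain) | COC(=O)C1C(C(C)CO[Si](CC)(CC)CC)C12C[C@@H](CCI)[C@H](O[Si](C)(C)C(C)(C)C)C2 | intermediate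
10 | methyl tert-butyldimethylsilyl ketene acetal of 9 (exocyclic C=C on the cyclopropane; ring stereocentres as in 9) | COC(O[Si](C)(C)C(C)(C)C)=C1C(C(C)CO[Si](CC)(CC)CC)C12C[C@@H](CCI)[C@H](O[Si](C)(C)C(C)(C)C)C2 | intermediate
11 | methyl pent-4-enoate | C=CCCC(=O)OC | starting material
12 | sodium (Z)-enolate of methyl 2-formylpent-4-enoate | [Na+].[O-]/C=C(/CC=C)C(=O)OC | intermediate
13 | methyl (2Z)-2-({[(trifluoromethyl)sulfonyl]oxy}methylidene)pent-4-enoate | C=CC/C(C(=O)OC)=C/OS(=O)(=O)C(F)(F)F | intermediate
14 | alkylzinc iodide from 10 (C–ZnI in place of C–I) | COC(O[Si](C)(C)C(C)(C)C)=C1C(C(C)CO[Si](CC)(CC)CC)C12C[C@@H](CC[Zn]I)[C@H](O[Si](C)(C)C(C)(C)C)C2 | intermediate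
15 | 10 with the iodoethyl group replaced by a (3Z)-4-(methoxycarbonyl)hepta-3,6-dien-1-yl chain | COC(O[Si](C)(C)C(C)(C)C)=C1C(C(C)CO[Si](CC)(CC)CC)C12C[C@@H](CC/C=C(/CC=C)C(=O)OC)[C@H](O[Si](C)(C)C(C)(C)C)C2 | intermediate
16 | dipolar trimethylenemethane (allyl anion over C-5/C-6/C-8, dioxycarbenium at C-7), drawn as one resonance form | CO[C+](O[Si](C)(C)C(C)(C)C)C([CH-]C(C)CO[Si](CC)(CC)CC)=C1C[C@@H](CC/C=C(/CC=C)C(=O)OC)[C@H](O[Si](C)(C)C(C)(C)C)C1 | intermediate
17 | B/C/D tricyclic cycloadduct with C-6=C-7 silyl ketene acetal, C-20 methyl ester, C-10 allyl, 16-O-silyl ether (C-5, C-8, C-9, C-10, C-13 as in the target) | CC(C)(C)[Si](C)(C)O[C@@H]1C[C@]23C[C@H]1CC[C@H]2[C@](C(=O)OC)(CC=C)[C@@H](C(C)CO[Si](CC)(CC)CC)C3=C(OC)O[Si](C)(C)C(C)(C)C | intermediate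
18 | B/C/D tricyclic hydroxy diester: C-7 and C-20 methyl esters, C-10 allyl, C-5 (1-hydroxypropan-2-yl), 16-O-silyl ether (C-4 and C-6 epimer mixtures) | CC(C)(C)[Si](C)(C)O[C@@H]1C[C@]23C[C@H]1CC[C@H]2[C@](C(=O)OC)(CC=C)[C@@H](C(C)CO)C3C(=O)OC | intermediate
19 | 18 with the C-6 ester in the natural configuration (trans to the C-5 side chain) | CC(C)(C)[Si](C)(C)O[C@@H]1C[C@]23C[C@H]1CC[C@H]2[C@](C(=O)OC)(CC=C)[C@@H](C(C)CO)[C@@H]3C(=O)OC | intermediate
20 | transposed 20,19-lactone (carbonyl at C-20, oxygen on C-19), C-7 methyl ester, C-4 epimer mixture | CC(C)(C)[Si](C)(C)O[C@@H]1C[C@]23C[C@H]1CC[C@H]2[C@@]4(CC=C)C(=O)OCC(C)[C@H]4[C@@H]3C(=O)OC | intermediate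
21 | 19,20-diol, C-7 methyl ester, C-4 epimer mixture | CC(C)(C)[Si](C)(C)O[C@@H]1C[C@]23C[C@H]1CC[C@H]2[C@](CO)(CC=C)[C@@H](C(C)CO)[C@@H]3C(=O)OC | intermediate
22 | 19,20-lactone (carbonyl at C-19, oxygen on C-20), C-4 epimer mixture | CC(C)(C)[Si](C)(C)O[C@@H]1C[C@]23C[C@H]1CC[C@H]2[C@@]4(CC=C)COC(=O)C(C)[C@H]4[C@@H]3C(=O)OC | intermediate
23 | lithium enolate of lactone 22 (C-4=C-19) | CC(C)(C)[Si](C)(C)O[C@@H]1C[C@]23C[C@H]1CC[C@H]2[C@@]4(CC=C)COC(O[Li])=C(C)[C@H]4[C@@H]3C(=O)OC | intermediate
24 | lactone with quaternary C-4 carrying methyl and 2-(phenylsulfinyl)ethyl (sulfur epimers) | CC(C)(C)[Si](C)(C)O[C@@H]1C[C@]23C[C@H]1CC[C@H]2[C@@]4(CC=C)COC(=O)[C@](C)(CCS(=O)c5ccccc5)[C@H]4[C@@H]3C(=O)OC | intermediate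
25 | lactone with quaternary C-4 carrying methyl and vinyl, vinyl cis to the C-10 allyl group | CC(C)(C)[Si](C)(C)O[C@@H]1C[C@]23C[C@H]1CC[C@H]2[C@@]4(CC=C)COC(=O)[C@](C)(C=C)[C@H]4[C@@H]3C(=O)OC | intermediate
26 | tetracyclic 19,20-lactone with ring-A 2,3-alkene, C-7 methyl ester, 16-O-silyl ether | CC(C)(C)[Si](C)(C)O[C@@H]1C[C@]23C[C@H]1CC[C@H]2[C@]45COC(=O)[C@](C)(C=CC4)[C@H]5[C@@H]3C(=O)OC | intermediate
27 | C-16 alcohol of 26 | O[C@@H]1C[C@]23C[C@H]1CC[C@H]2[C@]45COC(=O)[C@](C)(C=CC4)[C@H]5[C@@H]3C(=O)OC | intermediate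
28 | C-16 ketone with ring-A 2,3-alkene | O=C1C[C@]23C[C@H]1CC[C@H]2[C@]45COC(=O)[C@](C)(C=CC4)[C@H]5[C@@H]3C(=O)OC | intermediate
29 | C-16 ketone with cis-2,3-diol (both hydroxyls on the face of the C-4 methyl group), C-7 methyl ester | O=C1C[C@]23C[C@H]1CC[C@H]2[C@]45COC(=O)[C@](C)([C@@H](O)[C@@H](O)C4)[C@H]5[C@@H]3C(=O)OC | intermediate
30 | methyl ester of the target | C=C1C[C@]23C[C@H]1CC[C@H]2[C@]45COC(=O)[C@](C)([C@@H](O)[C@@H](O)C4)[C@H]5[C@@H]3C(=O)OC | intermediate
31 | CNP0332607.1 | C=C1C[C@]23C[C@H]1CC[C@H]2[C@]12COC(=O)[C@](C)([C@@H](O)[C@@H](O)C1)[C@H]2[C@@H]3C(=O)O | target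

**Step count**

Total steps: 21. Longest linear sequence: 19 steps (steps 1–3, 5–7 and 9–21, from compound 1).

**Steps most likely to fail**

Step 10 (Proposed new method). The C-5–C-8 bond may not ionise before the silyl group migrates from oxygen to carbon or the ketene acetal is protonated, or the enoate may be taken up with poor endo/exo discrimination, which would scramble C-5. The fallback uses the known zerovalent-palladium-catalysed intramolecular [3+2] cycloaddition of a methylenecyclopropane with a tethered acceptor alkene (distal C–C insertion), followed by oxidative adjustment of the exocyclic carbon. It sets out from 9 and comes back at 18. Reduction of 9 with i-Bu2AlH should give the cyclopropylmethanol F1. NaH, CS2 and MeI convert it into the S-methyl xanthate F2, and Chugaev pyrolysis gives the methylenecyclopropane F3. Zinc insertion gives the alkylzinc iodide F4, and Negishi coupling with 13 gives the methylenecyclopropane enoate F5. Pd2(dba)3 and P(Oi-Pr)3 in dioxane at 100 °C should then give the tricyclic exocyclic alkene F6. Epoxidation of the more substituted alkene with mCPBA gives the spiro-epoxide F7, BF3·OEt2 rearranges it to the aldehyde F8, and I2/KOH/MeOH oxidises this to the silyl-protected diester F9. Pyridinium p-toluenesulfonate in MeOH removes the triethylsilyl group and returns 18.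

Step 14. Michael addition at the hindered tertiary enolate carbon may be too slow, or attack may come from the concave face. The fallback delivers C-3 intramolecularly, so that only the required C-4 configuration can form; it sets out from 22 and comes back at 26. LiN(i-Pr)2 and CBr4 give the bromo lactone F10 (either epimer serves). Hydroboration of the allyl group with 9-BBN and oxidation with NaBO3 give the primary alcohol F11, and Dess–Martin oxidation gives the aldehyde F12. An intramolecular SmI2 Reformatsky reaction closes ring A to the hydroxy lactone F13, and dehydration with Martin sulfurane, which can only proceed towards C-2, gives 26.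

Step 6. Carbene dimerisation, or ylide formation at iodine, may outrun transfer to the hindered trisubstituted alkene. The fallback replaces carbene transfer by a ketene [2+2] cycloaddition and Favorskii ring contraction; it sets out from 8 and comes back at 9. Dichloroketene (Cl2CHCOCl, Et3N) should add to the electron-rich alkene to give the dichlorocyclobutanone F14, either regiochemistry leading to the same cyclopropane. Zn in AcOH removes one chlorine to give the chlorocyclobutanone F15, and NaOMe in MeOH contracts the ring to 9.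

**Further compounds**

F1 | step 10 | cyclopropylmethanol from reduction of 9 | OCC1C(C(C)CO[Si](CC)(CC)CC)C12C[C@@H](CCI)[C@H](O[Si](C)(C)C(C)(C)C)C2
F2 | step 10 | S-methyl xanthate of F1 | CSC(=S)OCC1C(C(C)CO[Si](CC)(CC)CC)C12C[C@@H](CCI)[C@H](O[Si](C)(C)C(C)(C)C)C2
F3 | step 10 | spiro methylenecyclopropane (exocyclic CH2 on C-6) | C=C1C(C(C)CO[Si](CC)(CC)CC)C12C[C@@H](CCI)[C@H](O[Si](C)(C)C(C)(C)C)C2
F4 | step 10 | alkylzinc iodide of F3 | C=C1C(C(C)CO[Si](CC)(CC)CC)C12C[C@@H](CC[Zn]I)[C@H](O[Si](C)(C)C(C)(C)C)C2
F5 | step 10 | methylenecyclopropane with tethered (Z)-enoate | C=C1C(C(C)CO[Si](CC)(CC)CC)C12C[C@@H](CC/C=C(/CC=C)C(=O)OC)[C@H](O[Si](C)(C)C(C)(C)C)C2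
F6 | step 10 | B/C/D tricycle with exocyclic methylene on C-6 | CC(C)(C)[Si](C)(C)O[C@@H]1C[C@]23C[C@H]1CC[C@H]2[C@](C(=O)OC)(CC=C)[C@@H](C(C)CO[Si](CC)(CC)CC)C3=C
F7 | step 10 | spiro-epoxide at C-6 | CC(C)(C)[Si](C)(C)O[C@@H]1C[C@]23C[C@H]1CC[C@H]2[C@](C(=O)OC)(CC=C)[C@@H](C(C)CO[Si](CC)(CC)CC)C34CO4
F8 | step 10 | C-7 aldehyde | CC(C)(C)[Si](C)(C)O[C@@H]1C[C@]23C[C@H]1CC[C@H]2[C@](C(=O)OC)(CC=C)[C@@H](C(C)CO[Si](CC)(CC)CC)C3C=O
F9 | step 10 | triethylsilyl ether of 18 | CC(C)(C)[Si](C)(C)O[C@@H]1C[C@]23C[C@H]1CC[C@H]2[C@](C(=O)OC)(CC=C)[C@@H](C(C)CO[Si](CC)(CC)CC)C3C(=O)OC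
F10 | step 14 | C-4 bromo lactone | CC(C)(C)[Si](C)(C)O[C@@H]1C[C@]23C[C@H]1CC[C@H]2[C@@]4(CC=C)COC(=O)C(C)(Br)[C@H]4[C@@H]3C(=O)OC
F11 | step 14 | C-4 bromo lactone with 3-hydroxypropyl group on C-10 | CC(C)(C)[Si](C)(C)O[C@@H]1C[C@]23C[C@H]1CC[C@H]2[C@@]4(CCCO)COC(=O)C(C)(Br)[C@H]4[C@@H]3C(=O)OC
F12 | step 14 | C-4 bromo lactone with 3-oxopropyl group on C-10 | CC(C)(C)[Si](C)(C)O[C@@H]1C[C@]23C[C@H]1CC[C@H]2[C@@]4(CCC=O)COC(=O)C(C)(Br)[C@H]4[C@@H]3C(=O)OC
F13 | step 14 | tetracyclic 3-hydroxy 19,20-lactone | CC(C)(C)[Si](C)(C)O[C@@H]1C[C@]23C[C@H]1CC[C@H]2[C@]45COC(=O)[C@](C)(C(O)CC4)[C@H]5[C@@H]3C(=O)OC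
F14 | step 6 | spiro 2,2-dichlorocyclobutanone | O=C1C(C(C)CO[Si](CC)(CC)CC)C2(C[C@@H](CCI)[C@H](O[Si](C)(C)C(C)(C)C)C2)C1(Cl)Cl
F15 | step 6 | spiro 2-chlorocyclobutanone | O=C1C(C(C)CO[Si](CC)(CC)CC)C2(C[C@@H](CCI)[C@H](O[Si](C)(C)C(C)(C)C)C2)C1Cl
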